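**Plan**

1. Retrosynthesis: the Ar–CH2–ring A bridge is cut first (formaldehyde union of aspidinol with a ring A monomer). Ring A, numbered as the cyclohexa-2,5-dien-1-one (C1 C=O, C2 butanoyl, C3 OH, C4 quaternary, C5 OH, C6 bridge carbon), is then cut at C2–C3 and C4–C5.
2. Enabling feature: ring A is a cyclohexane-1,3,5-trione whose quaternary C4 lies between two carbonyl-level carbons. C3/C4 are therefore the carboxyl and α-carbon of 2,5-dimethylhex-4-enoic acid, and C5–C6–C1–C2 is a β-keto-acyl chain. The prenyl CH= carbon is γ to C3, so this acid can be held as a γ-lactone.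
3. Forward: the lactone (3 steps) and a masked 3,5-dioxooctanoic acid (4 steps) are joined in one flask. The lactone enolate is C-acylated (C4–C5), the γ-carbon of the chain closes onto the lactone carbonyl (C2–C3), and the released β-phosphinoyl alkoxide collapses to the prenyl olefin. Acid unmasking and CH2 bridging follow.
4. Stereochemistry: a CBS reduction sets the lactone carbinol carbon (the future prenyl CH=). This centre sends the acyl group to the opposite face of C4 and is erased in the same flask.

Key step: step 8

Remark: aspidinol is taken as a purchasable natural product, and ring A is treated in the enol tautomer of the target SMILES (its tautomers interconvert freely).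

**Step 1**
Reactants: 1 isopropyldiphenylphosphine
Product: 2 isopropyldiphenylphosphine oxide
Conditions: H2O2 (30% aq.), CH2Cl2, 0 °C to rt
Reagents that add atoms: hydrogen peroxide, OO
Why: Oxidation of a tertiary phosphine to its oxide by hydrogen peroxide is fast and clean and installs the group needed for the later Horner–Wittig elimination.

**Step 2**
Reactants: 2 isopropyldiphenylphosphine oxide; 3 dimethyl 2-methylsuccinate (racemic)
Product: 4 methyl 5-(diphenylphosphoryl)-2,5-dimethyl-4-oxohexanoate (racemic)
Conditions: 2 (2 equiv), n-BuLi, THF, −78 °C; then 3, −78 to −40 °C; aq. NH4Cl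
Reagents that add atoms: none
Why: C-acylation of an α-lithiated alkyldiphenylphosphine oxide by an ester (Claisen-type) should take place at the unbranched CH2CO2Me group of 3, since the ester next to the methine is shielded from the tertiary carbanion, and the second equivalent of anion takes up the acidic proton of the keto ester.

**Step 3**
Reactants: 4 methyl 5-(diphenylphosphoryl)-2,5-dimethyl-4-oxohexanoate
Product: 6 (5R)-5-[2-(diphenylphosphoryl)propan-2-yl]-3-methyloxolan-2-one (both C3 epimers), via hydroxy ester 5 (not isolated)
Conditions: (S)-2-methyl-CBS-oxazaborolidine (0.2 equiv), BH3·SMe2, THF, −20 °C; MeOH quench; then p-TsOH·H2O (cat.), toluene, 80 °C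
Reagents that add atoms: none
Why: In the CBS reduction the tertiary phosphinoyl-bearing carbon takes the large-group position against the CH2 group, so the (S)-catalyst should give the (4R) carbinol, and acid then closes the γ-lactone (lactonization); the C3 epimers converge on enolisation in step 8.

**Step 4**
Reactants: 7 ethyl 3-oxohexanoate
Product: 8 ethyl 2-(2-propyl-1,3-dioxolan-2-yl)acetate
Conditions: ethylene glycol, p-TsOH·H2O (cat.), toluene, reflux with water separation
Reagents that add atoms: ethane-1,2-diol, OCCO
Why: Ketalisation of the ketone of a β-keto ester masks the future butanoyl carbonyl and removes the acidity beside it, which the strong bases of steps 5 and 8 require.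

**Step 5**
Reactants: 8 ethyl 2-(2-propyl-1,3-dioxolan-2-yl)acetate
Product: 9 methyl 3-oxo-4-(2-propyl-1,3-dioxolan-2-yl)butanoate
Conditions: methyl acetate, LiN(iPr)2 (2.2 equiv each), THF, −78 °C; then 8, −78 to 0 °C; aq. NH4Cl
Reagents that add atoms: methyl acetate, CC(=O)OC
Why: Crossed Claisen condensation of the lithium enolate of methyl acetate with the ester should give the β-keto ester, which is held as its enolate and so is safe from a second addition.

**Step 6**
Reactants: 9 methyl 3-oxo-4-(2-propyl-1,3-dioxolan-2-yl)butanoate
Product: 10 methyl (2E)-3-methoxy-4-(2-propyl-1,3-dioxolan-2-yl)but-2-enoate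
Conditions: HC(OMe)3 (3 equiv, no added methanol), p-TsOH·H2O (cat.), rt; Et3N quench
Reagents that add atoms: trimethyl orthoformate, COC(OC)OC
Why: Acid-catalysed enol ether formation from a β-keto ester with an orthoformate (ketalisation, then loss of methanol) should give the conjugated (E)-β-methoxy enoate, and working without methanol as solvent should keep the dioxolane from exchanging.

**Step 7**
Reactants: 10 methyl (2E)-3-methoxy-4-(2-propyl-1,3-dioxolan-2-yl)but-2-enoate
Product: 11 (2E)-3-methoxy-4-(2-propyl-1,3-dioxolan-2-yl)but-2-enoic acid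
Conditions: LiOH, THF/MeOH/H2O, 50 °C; then cold 1 M HCl to pH 4
Reagents that add atoms: lithium hydroxide, [Li+].[OH-]
Why: Saponification of the vinylogous carbonate ester needs warming but leaves ketal and enol ether untouched, and a cold, brief acidification to pH 4 should spare the ketal.

**Step 8**
Reactants: 11 (2E)-3-methoxy-4-(2-propyl-1,3-dioxolan-2-yl)but-2-enoic acid; 6 (5R)-5-[2-(diphenylphosphoryl)propan-2-yl]-3-methyloxolan-2-one
Product: 15 (6S)-5-hydroxy-3-methoxy-6-methyl-6-(3-methylbut-2-en-1-yl)-4-(2-propyl-1,3-dioxolan-2-yl)cyclohexa-2,4-dien-1-one, via acid chloride 12 (not isolated), via acylated lactone 13 (not isolated), via hydroxy phosphine oxide 14 (not isolated)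
Conditions: 11, 1-chloro-N,N,2-trimethylprop-1-en-1-amine, CH2Cl2, 0 °C to rt, evaporate; 6, LiN(iPr)2 (1.1 equiv), THF, −78 °C; add 12, −78 to −30 °C; KN(SiMe3)2 (3 equiv), −78 °C to rt; DMF, 50 °C; aq. NH4Cl
Reagents that add atoms: none
Why: Proposed new method: the lithium enolate of 6 should be C-acylated by 12 at its α-carbon (ring A C4) on the face away from the substituent on lactone C-5 (bond C4–C5, 13); KN(SiMe3)2 should then remove a γ-proton of the β-methoxy enone, the γ-carbon of the dienolate (ring A C2) attacks the lactone carbonyl and the ring oxygen leaves as an alkoxide (bond C2–C3, 14), and this alkoxide, β to P(O)Ph2, should undergo Horner–Wittig syn-elimination of diphenylphosphinate to return the prenyl olefin. The closest known reaction types are the C-acylation of α-substituted lactone enolates by acid chlorides, the Dieckmann-type intramolecular Claisen condensation of an enolate onto a lactone and the Horner–Wittig elimination of β-hydroxy phosphine oxides, but their union as an anionic [4+2] annulation that turns a butyrolactone into a cyclohexane-1,3,5-trione mono enol ether has not been shown. Ring A closes by a 6-(enolendo)-exo-trig attack of the dienolate γ-carbon on the lactone C=O, since attack through the α-carbon or the oxygen would give four-membered rings. The one new stereocentre (C4) is set in the acylation by 1,3-induction: the enolate geometry is fixed by the five-membered ring and the bulky C(CH3)2P(O)Ph2 group on lactone C-5 blocks one face, so the acyl group enters trans to it and the (5R) carbinol of 6 becomes the C4 configuration required (4R in 16 and 18); C4 carries no proton and cannot epimerise afterwards. The step needs C- over O-acylation (lithium enolate in THF, acid chloride), γ-deprotonation only (C4 is quaternary and the ketal removes the acidity beside the masked ketone) and elimination over retro-addition of the alkoxide (potassium counter-ion, DMF, warming), and the masked butanoyl group on C2 keeps ring A unsymmetrical so that its enolate stays chiral.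

**Step 9**
Reactants: 15 (6S)-5-hydroxy-3-methoxy-6-methyl-6-(3-methylbut-2-en-1-yl)-4-(2-propyl-1,3-dioxolan-2-yl)cyclohexa-2,4-dien-1-one
Product: 16 (4R)-2-butanoyl-3,5-dihydroxy-4-methyl-4-(3-methylbut-2-en-1-yl)cyclohexa-2,5-dien-1-one
Conditions: HCl (1 M aq.), THF, rt
Reagents that add atoms: water, O
Why: Dilute aqueous acid should hydrolyse the dioxolane to the butanoyl ketone (acetal hydrolysis) and the vinylogous methyl ester to the enol, while room temperature should keep the prenyl olefin from adding to a neighbouring enol; the quaternary carbon is not touched.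

**Step 10**
Reactants: 16 (4R)-2-butanoyl-3,5-dihydroxy-4-methyl-4-(3-methylbut-2-en-1-yl)cyclohexa-2,5-dien-1-one; 17 aspidinol [1-(2,6-dihydroxy-4-methoxy-3-methylphenyl)butan-1-one]
Product: 18 (4R)-2-butanoyl-6-[(3-butanoyl-2,4-dihydroxy-6-methoxy-5-methylphenyl)methyl]-3,5-dihydroxy-4-methyl-4-(3-methylbut-2-en-1-yl)cyclohexa-2,5-dien-1-one (CNP0219644.1)
Conditions: HCHO (37% aq., 1 equiv), NaOH (aq.), MeOH, 0 °C to rt; then 1 M HCl
Reagents that add atoms: formaldehyde, C=O
Why: Base-mediated formaldehyde condensation (hydroxymethylation, loss of water to a methide, conjugate capture), the usual way to methylene-bridged acylphloroglucinol dimers, should join the only free nucleophilic carbon of each partner (C6 of ring A in 16, C5 of 17), with the two symmetrical dimers expected as separable by-products.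

**Compound list**

1 | isopropyldiphenylphosphine | CC(C)P(c1ccccc1)c1ccccc1 | starting material
2 | isopropyldiphenylphosphine oxide | CC(C)P(=O)(c1ccccc1)c1ccccc1 | intermediate
3 | dimethyl 2-methylsuccinate (racemic) | COC(=O)CC(C)C(=O)OC | starting material
4 | methyl 5-(diphenylphosphoryl)-2,5-dimethyl-4-oxohexanoate (racemic) | COC(=O)C(C)CC(=O)C(C)(C)P(=O)(c1ccccc1)c1ccccc1 | intermediate
5 | methyl (4R)-5-(diphenylphosphoryl)-4-hydroxy-2,5-dimethylhexanoate (both C2 epimers) | COC(=O)C(C)C[C@@H](O)C(C)(C)P(=O)(c1ccccc1)c1ccccc1 | intermediate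
6 | (5R)-5-[2-(diphenylphosphoryl)propan-2-yl]-3-methyloxolan-2-one (both C3 epimers) | CC1C[C@H](C(C)(C)P(=O)(c2ccccc2)c2ccccc2)OC1=O | intermediate
7 | ethyl 3-oxohexanoate | CCCC(=O)CC(=O)OCC | starting material
8 | ethyl 2-(2-propyl-1,3-dioxolan-2-yl)acetate | CCCC1(CC(=O)OCC)OCCO1 | intermediate
9 | methyl 3-oxo-4-(2-propyl-1,3-dioxolan-2-yl)butanoate | CCCC1(CC(=O)CC(=O)OC)OCCO1 | intermediate
10 | methyl (2E)-3-methoxy-4-(2-propyl-1,3-dioxolan-2-yl)but-2-enoate | CCCC1(C/C(OC)=C\C(=O)OC)OCCO1 | intermediate
11 | (2E)-3-methoxy-4-(2-propyl-1,3-dioxolan-2-yl)but-2-enoic acid | CCCC1(C/C(OC)=C\C(=O)O)OCCO1 | intermediate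
12 | (2E)-3-methoxy-4-(2-propyl-1,3-dioxolan-2-yl)but-2-enoyl chloride | CCCC1(C/C(OC)=C\C(=O)Cl)OCCO1 | intermediate
13 | (3R,5R)-5-[2-(diphenylphosphoryl)propan-2-yl]-3-[(2E)-3-methoxy-4-(2-propyl-1,3-dioxolan-2-yl)but-2-enoyl]-3-methyloxolan-2-one | C[C@]1(C(=O)/C=C(OC)\CC2(CCC)OCCO2)C[C@H](C(C)(C)P(=O)(c2ccccc2)c2ccccc2)OC1=O | intermediate
14 | (6S)-6-[(2R)-3-(diphenylphosphoryl)-2-hydroxy-3-methylbutyl]-5-hydroxy-3-methoxy-6-methyl-4-(2-propyl-1,3-dioxolan-2-yl)cyclohexa-2,4-dien-1-one (present as its potassium salt) | CCCC1(OCCO1)C2=C(O)[C@](C)(C[C@@H](O)C(C)(C)P(=O)(c3ccccc3)c3ccccc3)C(=O)C=C2OC | intermediate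
15 | (6S)-5-hydroxy-3-methoxy-6-methyl-6-(3-methylbut-2-en-1-yl)-4-(2-propyl-1,3-dioxolan-2-yl)cyclohexa-2,4-dien-1-one | CCCC1(OCCO1)C2=C(O)[C@](C)(CC=C(C)C)C(=O)C=C2OC | intermediate
16 | (4R)-2-butanoyl-3,5-dihydroxy-4-methyl-4-(3-methylbut-2-en-1-yl)cyclohexa-2,5-dien-1-one | CCCC(=O)C1=C(O)[C@](C)(CC=C(C)C)C(O)=CC1=O | intermediate
17 | aspidinol, 1-(2,6-dihydroxy-4-methoxy-3-methylphenyl)butan-1-one | CCCC(=O)c1c(O)c(C)c(OC)cc1O | starting material
18 | (4R)-2-butanoyl-6-[(3-butanoyl-2,4-dihydroxy-6-methoxy-5-methylphenyl)methyl]-3,5-dihydroxy-4-methyl-4-(3-methylbut-2-en-1-yl)cyclohexa-2,5-dien-1-one | CCCC(=O)C1=C(O)[C@](C)(CC=C(C)C)C(O)=C(Cc2c(O)c(C(=O)CCC)c(O)c(C)c2OC)C1=O | target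

**Step count and risks**

Total step count: 10. Longest linear sequence: 7 (steps 4, 5, 6, 7, 8, 9, 10).

Steps most likely to fail:

1. Step 8 (proposed new method). Several processes could derail it:
   - O-acylation, or proton transfer from the acid chloride to the enolate, in place of C-acylation.
   - Loss of facial control if the phosphoryl oxygen delivers the electrophile to its own face.
   - Failure of the hindered γ-carbanion to close onto the lactone carbonyl.
   - Retro-addition of the alkoxide in place of elimination.

   The fallback uses known chemistry, sets out from 17 and returns at 16. Aspidinol 17 would be O-demethylated with BBr3 (CH2Cl2, −78 °C to rt) to 1-(2,4,6-trihydroxy-3-methylphenyl)butan-1-one F1. Alkylative dearomatisation of F1 with prenyl bromide (NaOMe, MeOH, 0 °C) at the methyl-bearing ring carbon should give racemic 2-butanoyl-3,5-dihydroxy-4-methyl-4-(3-methylbut-2-en-1-yl)cyclohexa-2,5-dien-1-one F2, to be separated from the aromatic product of prenylation at the free ring carbon. Preparative chromatography on a chiral stationary phase would then deliver the (4R) enantiomer 16.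

2. Step 10. Statistical competition between cross- and self-condensation, and further reaction of the methide with a second molecule of the same partner, could consume both monomers. The fallback sets out from 17 and returns at 18. Aspidinol 17 would be aminomethylated at its free ring carbon with N,N-dimethylmethyleneiminium iodide (CH2Cl2, rt; Mannich reaction) to 1-{3-[(dimethylamino)methyl]-2,6-dihydroxy-4-methoxy-5-methylphenyl}butan-1-one F3. Heating F3 with 16 (toluene, 100 °C) should expel dimethylamine and let the resulting quinone methide be captured by C6 of 16 alone, giving 18 without symmetrical dimers.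

3. Step 9. Acid-promoted addition of an enol oxygen to the prenyl olefin (ring closure to a chroman), or incomplete cleavage of the vinylogous methyl ester, could occur. The fallback sets out from 15 and returns at 16 and removes the methyl group by substitution instead of hydrolysis. Pyridinium p-toluenesulfonate in wet acetone (rt) should open only the ketal of 15 to (6S)-4-butanoyl-5-hydroxy-3-methoxy-6-methyl-6-(3-methylbut-2-en-1-yl)cyclohexa-2,4-dien-1-one F4. NaSEt (DMF, 60 °C) would then dealkylate the vinylogous ester by SN2 attack at the methyl carbon under non-acidic conditions to give 16.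

**Further compounds**

F1 | step 8 | 1-(2,4,6-trihydroxy-3-methylphenyl)butan-1-one | CCCC(=O)c1c(O)c(C)c(O)cc1O
F2 | step 8 | racemic 2-butanoyl-3,5-dihydroxy-4-methyl-4-(3-methylbut-2-en-1-yl)cyclohexa-2,5-dien-1-one | CCCC(=O)C1=C(O)C(C)(CC=C(C)C)C(O)=CC1=O
F3 | step 10 | 1-{3-[(dimethylamino)methyl]-2,6-dihydroxy-4-methoxy-5-methylphenyl}butan-1-one | CCCC(=O)c1c(O)c(C)c(OC)c(CN(C)C)c1O
F4 | step 9 | (6S)-4-butanoyl-5-hydroxy-3-methoxy-6-methyl-6-(3-methylbut-2-en-1-yl)cyclohexa-2,4-dien-1-one | CCCC(=O)C1=C(O)[C@](C)(CC=C(C)C)C(=O)C=C1OC
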